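**Retrosynthetic overview**
1. 11 ⇒ 9: the C15–O bond is made last by 1,3-hydroxyl transposition of a C13 tertiary vinyl carbinol (C13–O → C15–O, 13E alkene created). This carbinol, inherited from nerolidol, is carried through as a masked allylic alcohol that cannot extend the radical cascade and is inert to acetylation.
2. 9 ⇒ 7: C3–O acetyl bond by acetylation of the axial 3α-alcohol, which comes from the C3 ketone by equatorial hydride delivery.
3. 7 ⇒ 6: ring A (C4–C5) and ring B (C9–C10) are closed together, with the exocyclic C8=C17 alkene, in one enantioselective oxidative radical bicyclisation of an acyclic β-keto ester.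
4. 6 ⇒ 3 + 4: C1–C2 bond by dianion alkylation; bromide 3 from (E)-nerolidol 1 by allylic C–H hydroxylation (C12–O) and bromination.
5. Ring order: ring A, then ring B, within the single cascade of step 4; no other ring.

Assumption: commercial (E)-nerolidol is racemic at its carbinol carbon, so 2, 3 and 6–9 are epimer mixtures at that centre (C13 of the labdane), which is erased in the last step. Labdane numbering is used for 7–11; the target is the normal-series labdane with 3α-OAc and 4β-CO2Me (3R,4R,5R,9S,10R,13E).

Step 1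
Reactants: 1 (E)-nerolidol [(6E)-3,7,11-trimethyldodeca-1,6,10-trien-3-ol, racemic]
Product: 2 (2E,6E)-2,6,10-trimethyldodeca-2,6,11-triene-1,10-diol
Conditions: SeO2 (0.3 equiv), t-BuOOH (3 equiv), salicylic acid (cat.), CH2Cl2, 0 °C to rt
Reagents that add atoms: tert-butyl hydroperoxide, CC(C)(C)OO (terminal oxygen source; SeO2, O=[Se]=O, is the oxygen-transfer catalyst)
Why: SeO2-catalysed allylic C–H hydroxylation (ene reaction then [2,3]-sigmatropic shift) is selective for the (E)-methyl of the terminal trisubstituted alkene of polyprenyl chains and leaves the tertiary vinyl carbinol untouched, giving the (2E)-allylic alcohol.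

Step 2
Reactants: 2 (2E,6E)-2,6,10-trimethyldodeca-2,6,11-triene-1,10-diol
Product: 3 (6E,10E)-12-bromo-3,7,11-trimethyldodeca-1,6,10-trien-3-ol
Conditions: CBr4 (1.1 equiv), PPh3 (1.15 equiv), CH2Cl2, −30 to 0 °C
Reagents that add atoms: carbon tetrabromide, BrC(Br)(Br)Br
Why: Appel bromination converts the primary allylic alcohol much faster than the tertiary carbinol at low temperature and proceeds without allylic shift, so the 10E geometry is kept.

Step 3
Reactants: 3 (6E,10E)-12-bromo-3,7,11-trimethyldodeca-1,6,10-trien-3-ol; 4 methyl 2-methyl-3-oxobutanoate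
Product: 6 methyl (6E,10E)-14-hydroxy-2,6,10,14-tetramethyl-3-oxohexadeca-6,10,15-trienoate, via keto ester dianion 5 (not isolated)
Conditions: 4 (2.3 equiv), NaH, THF, 0 °C; n-BuLi, 0 °C; then 3, −78 to 0 °C; aq NH4Cl
Reagents that add atoms: none
Why: Weiler dianion γ-alkylation (SN2 at the primary allylic bromide by the terminal carbanion) forms the C1–C2 bond with retention of alkene geometry; the excess dianion absorbs the proton of the free tertiary alcohol.

Step 4
Reactants: 6 methyl (6E,10E)-14-hydroxy-2,6,10,14-tetramethyl-3-oxohexadeca-6,10,15-trienoate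
Product: 7 methyl (4R,5R,9S,10R,13RS)-13-hydroxy-3-oxolabda-8(17),14-dien-19-oate
Conditions: Yb(OTf)3 (1.0 equiv), Ph-pybox (1.2 equiv) of the required handedness, 4 Å MS, CF3CH2OH, rt; then Mn(OAc)3·2H2O (2.2 equiv), Cu(OAc)2·H2O (1.0 equiv), −10 °C
Reagents that add atoms: none
Why: Proposed new method: enantioselective oxidative radical bicyclisation under chiral Lewis acid control. Yb(OTf)3/Ph-pybox chelates the 1,3-dicarbonyl unit of 6 and Mn(OAc)3 oxidises the bound enol to the α-keto ester radical, which stays on the chiral ytterbium centre so that one face of the planar chelate is shielded. 6-Endo attack on the (E)-C5=C10 alkene and then on the (E)-C8=C9 alkene through a chair–chair array gives the trans-decalin with axial 4β-ester, 10β-methyl, 5α-H and 9β side chain (4R,5R,9S,10R). Divalent copper then oxidises the tertiary C8 radical (organocopper, syn β-hydride loss from the freely rotating methyl) to the exocyclic alkene, and the monosubstituted vinyl group is too poor an acceptor to start a third ring. The closest known reactions are the racemic Mn(OAc)3/Cu(OAc)2 oxidative polyene cyclisation of α-methyl β-keto esters, its lanthanide triflate-promoted variant, and chiral Mg–bisoxazoline or Yb–pybox controlled atom-transfer radical cyclisations of α-bromo β-keto esters. The sense of induction cannot be predicted with confidence, so the ligand enantiomer that gives (4R,5R,9S,10R)-7 is chosen by trial.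

Step 5
Reactants: 7 methyl (4R,5R,9S,10R,13RS)-13-hydroxy-3-oxolabda-8(17),14-dien-19-oate
Product: 8 methyl (3R,4R,5R,9S,10R,13RS)-3,13-dihydroxylabda-8(17),14-dien-19-oate (3α-alcohol)
Conditions: LiBH(s-Bu)3 (2.5 equiv), THF, −78 °C; then H2O
Reagents that add atoms: none
Why: Bulky trialkylborohydride reduction: LiBH(s-Bu)3 attacks the C3 ketone along the equatorial trajectory (β face), avoiding the axial hydrogens at C1 and C5, to give the axial 3α-alcohol (3R) as with 3-oxo-4,4-disubstituted terpenoids; the hindered axial C19 ester is not reduced at −78 °C.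

Step 6
Reactants: 8 methyl (3R,4R,5R,9S,10R,13RS)-3,13-dihydroxylabda-8(17),14-dien-19-oate
Product: 9 methyl (3R,4R,5R,9S,10R,13RS)-3-acetoxy-13-hydroxylabda-8(17),14-dien-19-oate
Conditions: Ac2O, pyridine, 40 °C
Reagents that add atoms: acetic anhydride, CC(=O)OC(C)=O
Why: Acylation with Ac2O/pyridine without DMAP esterifies the secondary 3α-hydroxyl while the tertiary allylic carbinol stays free, so no protecting group is needed.

Step 7
Reactants: 9 methyl (3R,4R,5R,9S,10R,13RS)-3-acetoxy-13-hydroxylabda-8(17),14-dien-19-oate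
Product: 11 methyl (3R,4R,5R,9S,10R,13E)-3-acetoxy-15-hydroxylabda-8(17),13-dien-19-oate, via silyl ether 10 (not isolated)
Conditions: Ph3SiOReO3 (5 mol %), N,O-bis(trimethylsilyl)acetamide (1.2 equiv), Et2O, −50 to 0 °C; then 1 M aq citric acid, THF, rt
Reagents that add atoms: none
Why: Heptavalent rhenium oxo-catalysed 1,3-transposition of an allylic alcohol ([3,3]-sigmatropic shift of the perrhenate ester through a chair) moves oxygen from C13 to C15 and creates the trisubstituted alkene; silylation of the primary alcohol pulls the equilibrium, the 13E isomer is favoured (an estimated E:Z of about 4:1, larger chain pseudo-equatorial), and the 13Z isomer is removed on AgNO3-impregnated silica.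

**Compound list**
1 | (E)-nerolidol, (6E)-3,7,11-trimethyldodeca-1,6,10-trien-3-ol (racemic) | C=CC(C)(O)CC/C=C(\C)CCC=C(C)C | starting material
2 | (2E,6E)-2,6,10-trimethyldodeca-2,6,11-triene-1,10-diol | C=CC(C)(O)CC/C=C(\C)CC/C=C(\C)CO | intermediate
3 | (6E,10E)-12-bromo-3,7,11-trimethyldodeca-1,6,10-trien-3-ol | C=CC(C)(O)CC/C=C(\C)CC/C=C(\C)CBr | intermediate
4 | methyl 2-methyl-3-oxobutanoate | COC(=O)C(C)C(C)=O | starting material
5 | sodium lithium dianion of methyl 2-methyl-3-oxobutanoate (keto ester dianion) | COC(=O)C(C)=C([O-])[CH2-].[Na+].[Li+] | intermediate (not isolated)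
6 | methyl (6E,10E)-14-hydroxy-2,6,10,14-tetramethyl-3-oxohexadeca-6,10,15-trienoate | COC(=O)C(C)C(=O)CC/C(C)=C/CC/C(C)=C/CCC(C)(O)C=C | intermediate
7 | methyl (4R,5R,9S,10R,13RS)-13-hydroxy-3-oxolabda-8(17),14-dien-19-oate | C=C1CC[C@@H]2[C@](C)(CCC(=O)[C@]2(C)C(=O)OC)[C@H]1CCC(C)(O)C=C | intermediate
8 | methyl (3R,4R,5R,9S,10R,13RS)-3,13-dihydroxylabda-8(17),14-dien-19-oate | C=C1CC[C@@H]2[C@](C)(CC[C@@H](O)[C@]2(C)C(=O)OC)[C@H]1CCC(C)(O)C=C | intermediate
9 | methyl (3R,4R,5R,9S,10R,13RS)-3-acetoxy-13-hydroxylabda-8(17),14-dien-19-oate | C=C1CC[C@@H]2[C@](C)(CC[C@@H](OC(C)=O)[C@]2(C)C(=O)OC)[C@H]1CCC(C)(O)C=C | intermediate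
10 | methyl (3R,4R,5R,9S,10R,13E)-3-acetoxy-15-(trimethylsilyloxy)labda-8(17),13-dien-19-oate | C=C1CC[C@@H]2[C@](C)(CC[C@@H](OC(C)=O)[C@]2(C)C(=O)OC)[C@H]1CC/C(C)=C/CO[Si](C)(C)C | intermediate (not isolated)
11 | methyl (3R,4R,5R,9S,10R,13E)-3-acetoxy-15-hydroxylabda-8(17),13-dien-19-oate | C=C1CC[C@@H]2[C@](C)(CC[C@@H](OC(C)=O)[C@]2(C)C(=O)OC)[C@H]1CC/C(C)=C/CO | target

Total step count: 7. Longest linear sequence: 7 steps (1 to 11).

**Steps most likely to fail**

Step 4 (the new step). The enantioselectivity is untested under acetate-rich oxidative conditions, and the sense of induction has to be found by experiment. The tertiary allylic alcohol may ionise in CF3CH2OH with Yb(OTf)3, and the C13 hydroxyl may trap the oxidised C8 centre as an 8,13-ether. Fallback with known chemistry: setting out from 6, the racemic oxidative bicyclisation with Mn(OAc)3·2H2O and Cu(OAc)2·H2O in AcOH at room temperature gives 7 as the racemate, that is, together with its ring enantiomer methyl (4S,5S,9R,10S,13RS)-13-hydroxy-3-oxolabda-8(17),14-dien-19-oate F1. Preparative supercritical-fluid chromatography on a chiral stationary phase, with both C13 epimers of the wanted ring series pooled, returns the route at 7.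

Step 7. The E:Z ratio for a methyl versus primary-alkyl carbinol is only moderate, the equilibrium may stall, and the allyl cation could be captured by the C8=C17 alkene. Fallback: setting out from 9, acetylation of the tertiary carbinol (Ac2O, DMAP, Et3N) gives methyl (3R,4R,5R,9S,10R,13RS)-3,13-diacetoxylabda-8(17),14-dien-19-oate F2. A PdCl2(MeCN)2-catalysed [3,3] acetate shift under thermodynamic control (cyclisation-induced rearrangement, precedented on sclareol-type 13-acetates) then gives methyl (3R,4R,5R,9S,10R,13E)-3,15-diacetoxylabda-8(17),13-dien-19-oate F3. K2CO3 in MeOH at 0 °C cleaves only the primary allylic acetate and returns the route at 11.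

Step 3. The free tertiary alcohol quenches part of the dianion, and O-alkylation or α-alkylation by the resulting monoanion may lower the yield. Fallback: setting out from 3, silylation with Et3SiOTf and 2,6-lutidine gives (6E,10E)-12-bromo-3,7,11-trimethyl-3-(triethylsilyloxy)dodeca-1,6,10-triene F4. Alkylation of dianion 5 (1.1 equiv now suffices) gives methyl (6E,10E)-2,6,10,14-tetramethyl-3-oxo-14-(triethylsilyloxy)hexadeca-6,10,15-trienoate F5. HF·pyridine in THF removes the silyl group and returns the route at 6.

Further compounds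
F1 | step 4 | methyl (4S,5S,9R,10S,13RS)-13-hydroxy-3-oxolabda-8(17),14-dien-19-oate (ring enantiomer of 7) | C=C1CC[C@H]2[C@@](C)(CCC(=O)[C@@]2(C)C(=O)OC)[C@@H]1CCC(C)(O)C=C
F2 | step 7 | methyl (3R,4R,5R,9S,10R,13RS)-3,13-diacetoxylabda-8(17),14-dien-19-oate | C=C1CC[C@@H]2[C@](C)(CC[C@@H](OC(C)=O)[C@]2(C)C(=O)OC)[C@H]1CCC(C)(OC(C)=O)C=C
F3 | step 7 | methyl (3R,4R,5R,9S,10R,13E)-3,15-diacetoxylabda-8(17),13-dien-19-oate | C=C1CC[C@@H]2[C@](C)(CC[C@@H](OC(C)=O)[C@]2(C)C(=O)OC)[C@H]1CC/C(C)=C/COC(C)=O
F4 | step 3 | (6E,10E)-12-bromo-3,7,11-trimethyl-3-(triethylsilyloxy)dodeca-1,6,10-triene | C=CC(C)(O[Si](CC)(CC)CC)CC/C=C(\C)CC/C=C(\C)CBr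
F5 | step 3 | methyl (6E,10E)-2,6,10,14-tetramethyl-3-oxo-14-(triethylsilyloxy)hexadeca-6,10,15-trienoate | COC(=O)C(C)C(=O)CC/C(C)=C/CC/C(C)=C/CCC(C)(O[Si](CC)(CC)CC)C=C
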